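**The product.** You want X in long chains, and the average length is the X made divided by the chains begun, living and dead together.

in all of them: J 20 mM
- red: E 1.4 M; Z 5 mol%; run made earlier
- blue: E 2.2 M; Z 5 mol%; run made earlier
- ochre: E 1 M; Z 7.5 mol%; run made earlier
- noon: E 1.0 M; Z 5 mol%; time 2.5 min
- spring: E 1.0 M; Z 5 mol%; time 0.80 min

| run | time / min | X / % | E / % |
|---|---|---|---|
| red | 0.417 | 24 | 75 |
| red | 1.00 | 67 | 34 |
| red | 2.00 | 97 | 6 |
| red | 3.00 | 101 | 2 |
| blue | 0.833 | 82 | 18 |
| blue | 1.50 | 99 | 4 |
| blue | 2.50 | 102 | 0 |
| blue | 3.00 | 97 | 0 |
| ochre | 0.417 | 21 | 79 |
| ochre | 1.00 | 62 | 36 |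
| ochre | 2.00 | 86 | 10 |
| ochre | 3.00 | 98 | 0 |

(scatter of a reading: 2 percentage points)

- the average divides the monomer in chains by the number of chains begun, living and dead together
- what was read earlier has a scatter of 2 percentage points, one standard deviation
- reactions considered so far: E + Z -> Q + X; E + Q -> X + Q; Z + J -> L
- the earlier runs do not show the number of chains; that part of a forecast is a guess

- which of the two ends with the longer chains by the average number of monomer units in a chain (chains begun, living or dead) ("neither" if they lie within 10%) (noon / spring / neither)
- average number of monomer units in a chain (chains begun, living or dead) at the end, noon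
- average number of monomer units in a chain (chains begun, living or dead) at the end, spring

**Two flasks.** Noon looks like ochre: the E and J charges are equal, and noon carries a third less Z. My guess, which the readings cannot show, is that J takes Z one for one and quickly, before E does. In noon and spring that leaves 3.00% of the E charged, and I call this the live charge, the Z left as a fraction of the E charged once J has taken its equal share. Ochre has 5.50%, so noon keeps about half of ochre's live charge.

**The ceiling.** One over the live charge is the length at full conversion with every live Z begun, the target degree of polymerisation. That is 33.3 units for noon and 18.2 for ochre. Spring has noon's ceiling but 0.80 min against 2.5 min, so I expect noon to end longer, both below the ceiling.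

**The forecast.** It says noon ends longer, with 27 units (range 20 to 34) for noon and 12 (range 8.5 to 16) for spring. Its ground is that “J seems to scavenge Z nearly stoichiometrically and fast”.

**What came.** Noon ends at 31.5 units and spring at 15.6, so noon is longer.

    E + Z → Q + X (k = 0.0300 M⁻¹ s⁻¹)
    E + Q → X + Q, rate k2*[Q]*[E] (k = 0.580 M⁻¹ s⁻¹)
    Z + J → L (k = 22.0 M⁻¹ s⁻¹)

**The balance.** At the start of noon, E uses Z at 0.068 of the rate at which J uses it, and by 1.25 min L stands at 0.0200 M with J at 0%. The live charge less the unused Z, 5.8% of its charge, gives chains of 2.71% of the E charged in noon; the same balance in the neighbour with 12 mol% of Z, where 26% of Z is unused, gives 6.89%, Q there stands at 6.89% of the E charged, and that flask ends at 14.4 units.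

All runs stem from a simulated flask from invented constants; the scatter is artificial.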